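All runs were computed on assumed constants, noise included.

**Small charge.** With a small charge of catalyst, 49 mM, Wednesday's flask still held 75.3% of its substrate at 6.00 min. The new flasks keep substrate and held gas as before, change the catalyst, and are read at 12 min.

| flask | substrate | gas | catalyst | remark | time |
|---|---|---|---|---|---|
| Wednesday's | 2 M | 200 mM (held) | 49 mM | run made earlier |  |
| Monday's | 2 M | 200 mM (held) | 150 mM | run made earlier |  |
| Tuesday's | 2 M | 200 mM (held) | 430 mM | run made earlier |  |
| winter | 2.0 M | 200 mM (held) | 50 mM |  | 12 min |
| autumn | 2.0 M | 200 mM (held) | 100 mM |  | 12 min |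
| midnight | 2.0 M | 200 mM (held) | 200 mM |  | 12 min |
| summer | 2.0 M | 200 mM (held) | 400 mM |  | 12 min |

| run | time / min | target / % | substrate / % |
|---|---|---|---|
| Wednesday's | 0.500 | 2.9 | 97.5 |
| Wednesday's | 0.833 | 4.3 | 93.9 |
| Wednesday's | 1.50 | 5.8 | 94.0 |
| Wednesday's | 3.00 | 13.6 | 87.3 |
| Wednesday's | 6.00 | 21.9 | 75.3 |
| Monday's | 0.500 | 5.5 | 93.5 |
| Monday's | 1.50 | 16.8 | 78.5 |
| Monday's | 3.00 | 30.8 | 63.6 |
| Monday's | 4.00 | 36.8 | 53.2 |
| Monday's | 6.00 | 41.9 | 33.3 |
| Tuesday's | 0.500 | 14.6 | 84.2 |
| Tuesday's | 0.833 | 23.6 | 72.4 |
| Tuesday's | 1.50 | 34.2 | 52.0 |
| Tuesday's | 3.00 | 42.6 | 20.0 |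
| Tuesday's | 6.00 | 21.1 | 1.0 |

(each reading ± 1 percentage point)

- amount of target at the end, in percent of the substrate charged for winter, autumn, midnight, summer, in this order
- how the row runs (falls, then rises / rises, then falls / falls all the way / hardly changes / rises all the way)

- at the start none of the gas is in solution
- "hardly changes" means that all values lie within two and a half points (for a concentration: within two and a half percent of the largest)

**Odd pair.** At 6.00 min, Tuesday's flask, with 430 mM of catalyst, held 21.1% of target, less than the 41.9% in Monday's flask with 150 mM. The flask with more catalyst gave less target at the same hour.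

**The dose.** Winter's flask will end at 600 mM·min; we call this product of catalyst concentration and time the dose. Monday's flask reaches 600 mM·min at 4.00 min and Tuesday's reaches 645 mM·min at 1.50 min, and they read nearly alike: target 36.8% and 34.2%, substrate 53.2% and 52.0%. So, with substrate and held gas the same, we read the odd pair as two points on one curve, with Monday's flask at 900 mM·min and Tuesday's at 2580 mM·min, where its readings have passed their highest.

**Mean loss.** In Tuesday's flask substrate plus target fall short of the charge, and the shortfall grows by 64 percentage points from 1.50 min to 6.00 min. We replace the bent target curve by its mean over that stretch, 34.0%, and treat the loss as pseudo-first-order in target. That gives a dose of 1030 mM·min per factor e.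

**Our reckoning.** Winter's dose equals Monday's at 4.00 min, so we take the reading there, 36.8%. Autumn's 1200 mM·min lies near Tuesday's 1290 mM·min, which read 42.6%. Stepping from Tuesday's last reading gives midnight 25.1% and summer 2.43%. Taking the mean from the two end readings instead puts summer at 1.48%, so the way of taking the mean moves that estimate by about 0.95 points.

**The result.** The forecast, holding that “the runs should collapse on catalyst × time”, gave 35%, 43%, 25% and 2%: rises, then falls. The flasks give 36.1%, 42.3%, 22.6% and 2.60%: rises, then falls.

    substrate + reagent + catalyst → target + catalyst, rate k1*[substrate]*[reagent]*[catalyst]/(1 + ([substrate]/sat1)) (1.49 M, k = 0.186 /M²/s)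
    reagent + catalyst + target → catalyst + over-reaction product (k = 0.0840 /M²/s)
    gas ⇌ reagent, rate k3*(csat - [reagent]) (kL = 0.728 /s)

**Why it falls.** Autumn's flask at 6.00 min has winter's final dose of 600 mM·min, and the two hold 35.8% and 36.1% of target. Midnight's flask at 6.00 min, with reagent still 0.193 M against a saturation of 200 mM, has autumn's final dose and holds 42.5% against 42.3%. The row drops towards summer because target goes on with reagent over the catalyst to over-reaction product. With that path taken away, summer's flask ends at >99.9% of target instead of 2.60%.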